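1. Locants: ring C1 (CHOAc), C2 and C3 (CHOH), C4=C5 (C5 carries C7H2OBz), C6 (CHOBz); "up" is the face of the C1 oxygen.
2. Retrosynthesis: cleave the C1 acetate, then the C6 and C7 benzoates, raise C7 to a methyl ester, and finally cut the C2–O and C3–O bonds back to a C2=C3 alkene. This leaves methyl (5S,6S)-5,6-dihydroxycyclohexa-1,3-diene-1-carboxylate.
3. Enabling feature: the C4=C5 alkene with its C7 carbon and the trans C6/C1 diol of the target coincide, in absolute configuration, with the isochorismate-derived dihydrodiol acid; only the trans C2/C3 diol has to be added.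
4. Forward: the single carbocycle comes ready-made from glucose fermentation, so no ring is built chemically. Then esterification, one-flask epoxidation/hydrolysis of C2=C3, C1/C2 acetonide, C3 silyl ether, ester reduction, double benzoylation, acid deprotection and orthoester-mediated C1 acetylation.
5. Stereochemistry: C1 and C6 come from the enzymes, C2 from delivery of the epoxide oxygen by the C1 hydroxyl, and C3 from invertive opening of that epoxide by water.

Key step: step 3

Assumption (biocatalyst): an Escherichia coli K-12 strain with entA deleted and entC/entB plasmid-borne serves as whole-cell catalyst, D-glucose being the only carbon source.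
Assumption (carbon balance): more than one molecule of glucose is consumed per molecule of acid 4, because the seven carbons of 4 are assembled from two glucose-derived fragments and part of the glucose is respired. Further glucose is therefore entered in step 1 as an atom-supplying reagent, and only the last two pathway intermediates are numbered.
Assumption (conformation): in triol 13 and orthoacetate 14 the C6 benzoate is taken to sit pseudoaxial (allylic 1,2-strain against the C5–C7 substituent), which makes C1–O axial and C2–O, C3–O equatorial, as in the 2,3,4-triol of an α-rhamnopyranoside.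

**Route**

Step 1
Reactants: 1 D-glucose
Product: 4 (5S,6S)-5,6-dihydroxycyclohexa-1,3-diene-1-carboxylic acid, via chorismic acid 2 (not isolated), via isochorismic acid 3 (not isolated)
Conditions: Escherichia coli whole cells (entA deleted; entC, entB overexpressed), glucose/mineral-salt medium, pH 7, 37 °C, aerated fed-batch; cell removal, anion-exchange resin, lyophilisation
Reagents that add atoms: D-glucose 1, further molecules as carbon source (O=C[C@H](O)[C@@H](O)[C@H](O)[C@H](O)CO); water (O)
Why: Whole-cell biosynthesis along the shikimate pathway, which builds the seven carbons of 4 from glucose-derived erythrose 4-phosphate (four carbons) and phosphoenolpyruvate (three carbons) and attaches a second phosphoenolpyruvate as the enolpyruvyl ether of 2; overexpressed isochorismate synthase then exchanges the ring hydroxyl of chorismate for a water-derived hydroxyl next to the carboxyl-bearing carbon in a 1,5-SN2'' displacement, isochorismatase hydrolyses the enol ether with release of pyruvate, and the deleted dehydrogenase can no longer aromatise the product, so the trans-(5S,6S) diol is set entirely by the enzymes.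

Step 2
Reactants: 4 (5S,6S)-5,6-dihydroxycyclohexa-1,3-diene-1-carboxylic acid
Product: 5 methyl (5S,6S)-5,6-dihydroxycyclohexa-1,3-diene-1-carboxylate
Conditions: MeI, KHCO3, DMF, rt
Reagents that add atoms: iodomethane (CI)
Why: SN2 O-alkylation of the potassium carboxylate under near-neutral conditions, chosen over Fischer esterification because acid dehydrates the dihydrodiol to hydroxybenzoates; the weak base leaves the secondary alcohols and both stereocentres untouched.

Step 3
Reactants: 5 methyl (5S,6S)-5,6-dihydroxycyclohexa-1,3-diene-1-carboxylate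
Product: 7 methyl (3R,4S,5R,6S)-3,4,5,6-tetrahydroxycyclohex-1-ene-1-carboxylate, via syn-epoxide 6 (not isolated)
Conditions: mCPBA (1.1 equiv), CH2Cl2, 0 °C; then THF/H2O (1:1), HClO4 (cat.), 0 °C to rt, same flask
Reagents that add atoms: mCPBA (O=C(OO)c1cccc(Cl)c1); water (O)
Why: Prilezhaev oxygen transfer through the butterfly transition state, with the C1 hydroxyl hydrogen-bonded to the peracid and steering it onto its own face of C2=C3 (Henbest direction), should give syn-epoxide 6; protonated 6 is then opened by water in an SN2-like, invertive attack at allylic C3, so the C2–O and C3–O bonds of the target form in one flask. The closest known reaction types are the Henbest epoxidation of cyclohex-2-enols and the acid-catalysed hydrolysis of vinyl oxiranes to trans-diols familiar from conduritol chemistry. No ring of the product is closed: the oxirane arises by concerted [2+1] oxygen transfer and is reopened before isolation, the carbocycle staying untouched. C2 is controlled by the C1 carbinol (oxygen delivered cis to C1–O) and C3 by the epoxide itself (water enters anti to the C2 oxygen), which gives the 1,2-cis/2,3-trans triad. Chemoselectivity rests on the ester, which makes C4=C5 too electron-poor for the electrophilic peracid; facial selectivity on the allylic C1–OH, the C6–OH on the other face being only homoallylic; regioselectivity on allylic activation of C3, on inductive deactivation of C2 by the adjacent C1–O bond, and on the fact that SN2' attack would have to occur at C5, the fully substituted α-carbon of the enoate.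

Step 4
Reactants: 7 methyl (3R,4S,5R,6S)-3,4,5,6-tetrahydroxycyclohex-1-ene-1-carboxylate
Product: 8 methyl (3aR,4S,7R,7aS)-4,7-dihydroxy-2,2-dimethyl-3a,4,7,7a-tetrahydro-1,3-benzodioxole-5-carboxylate (C1/C2 acetonide; C3-OH and C6-OH free)
Conditions: Me2C(OMe)2, CSA (cat.), acetone, rt
Reagents that add atoms: 2,2-dimethoxypropane (COC(C)(C)OC)
Why: Acid-catalysed transacetalisation under thermodynamic control, in which only the cis C1/C2 pair can close an unstrained cis-fused dioxolane while the trans pairs C2/C3 and C6/C1 cannot, as in the 3,4-acetonide formation of shikimate esters.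

Step 5
Reactants: 8 C1/C2 acetonide diol ester
Product: 9 methyl (3aR,4S,7R,7aR)-7-[(tert-butyldimethylsilyl)oxy]-4-hydroxy-2,2-dimethyl-3a,4,7,7a-tetrahydro-1,3-benzodioxole-5-carboxylate (C3-OTBS; C6-OH free)
Conditions: TBSCl (1.05 equiv), imidazole, DMF, −20 to 0 °C
Reagents that add atoms: tert-butyldimethylsilyl chloride (CC(C)(C)[Si](C)(C)Cl)
Why: Sterically controlled silyl ether formation, since C3-OH is flanked by the unsubstituted vinylic C4–H whereas C6-OH is buttressed by the ester-bearing C5 (allylic 1,2-strain) and hydrogen-bonded to the ester carbonyl, so the bulky chlorosilane should take C3-OH.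

Step 6
Reactants: 9 C3-O-TBS acetonide ester
Product: 10 (3aR,4S,7R,7aR)-7-[(tert-butyldimethylsilyl)oxy]-5-(hydroxymethyl)-2,2-dimethyl-3a,4,7,7a-tetrahydro-1,3-benzodioxol-4-ol (C6-OH and C7-OH free)
Conditions: iBu2AlH (4 equiv), CH2Cl2, −78 °C; aq. KNaC4H4O6
Reagents that add atoms: none
Why: 1,2-Reduction of the α,β-unsaturated ester to the allylic alcohol by the electrophilic aluminium hydride (the free C6-OH consuming one equivalent as its aluminate), with silyl ether and acetonide inert and no stereocentre touched.

Step 7
Reactants: 10 C6,C7-diol; 11 benzoyl chloride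
Product: 12 [(3aR,4S,7R,7aR)-4-(benzoyloxy)-7-[(tert-butyldimethylsilyl)oxy]-2,2-dimethyl-3a,4,7,7a-tetrahydro-1,3-benzodioxol-5-yl]methyl benzoate
Conditions: BzCl (2.5 equiv), pyridine, DMAP (cat.), CH2Cl2, 0 °C to rt
Reagents that add atoms: benzoyl chloride 11 (O=C(Cl)c1ccccc1)
Why: DMAP-catalysed acylation of the only two free hydroxyls, the primary allylic C7-OH and the secondary allylic C6-OH, in one operation, the C1, C2 and C3 oxygens being masked.

Step 8
Reactants: 12 dibenzoate
Product: 13 [(3R,4S,5S,6S)-6-(benzoyloxy)-3,4,5-trihydroxycyclohex-1-en-1-yl]methyl benzoate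
Conditions: TFA/H2O (9:1), 0 °C to rt
Reagents that add atoms: none
Why: Acid hydrolysis of the isopropylidene acetal together with protodesilylation of the secondary TBS ether, under conditions that leave benzoates intact and avoid the base needed for acyl migration.

Step 9
Reactants: 13 C1,C2,C3-triol dibenzoate
Product: 15 [(3R,4S,5S,6S)-5-acetoxy-6-(benzoyloxy)-3,4-dihydroxycyclohex-1-en-1-yl]methyl benzoate, via cyclic orthoacetate 14 (not isolated)
Conditions: MeC(OMe)3 (1.5 equiv), CSA (cat.), MeCN, rt; then AcOH/H2O (4:1), rt; neutral work-up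
Reagents that add atoms: trimethyl orthoacetate (COC(C)(OC)OC); water (O)
Why: Orthoester-mediated monoacylation of a cis-1,2-diol, in which acid-catalysed exchange closes the cis-fused 2-methoxy-2-methyl-1,3-dioxolane on the C1/C2 pair (the trans C3-OH cannot close a comparable ring) and mild aqueous acid collapses the derived hemi-orthoester with the usual preference for axial ester and equatorial alcohol, here C1-OAc and free C2-OH, as in the 2-O-acetylation of α-rhamnopyranosides that carry free 3- and 4-hydroxyls.

**Compound list**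
1 | D-glucose | O=C[C@H](O)[C@@H](O)[C@H](O)[C@H](O)CO | starting material
2 | chorismic acid, (3R,4R)-3-[(1-carboxyethenyl)oxy]-4-hydroxycyclohexa-1,5-diene-1-carboxylic acid | C=C(C(=O)O)O[C@@H]1C=C(C(=O)O)C=C[C@H]1O | intermediate (not isolated)
3 | isochorismic acid, (5S,6S)-5-[(1-carboxyethenyl)oxy]-6-hydroxycyclohexa-1,3-diene-1-carboxylic acid | C=C(C(=O)O)O[C@H]1C=CC=C(C(=O)O)[C@@H]1O | intermediate (not isolated)
4 | (5S,6S)-5,6-dihydroxycyclohexa-1,3-diene-1-carboxylic acid | O[C@H]1C=CC=C(C(=O)O)[C@@H]1O | intermediate
5 | methyl (5S,6S)-5,6-dihydroxycyclohexa-1,3-diene-1-carboxylate | O[C@H]1C=CC=C(C(=O)OC)[C@@H]1O | intermediate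
6 | methyl (1S,4S,5R,6R)-4,5-dihydroxy-7-oxabicyclo[4.1.0]hept-2-ene-3-carboxylate (C2/C3 epoxide cis to C1-OH) | O[C@H]1[C@H]2O[C@H]2C=C(C(=O)OC)[C@@H]1O | intermediate (not isolated)
7 | methyl (3R,4S,5R,6S)-3,4,5,6-tetrahydroxycyclohex-1-ene-1-carboxylate | O[C@H]1[C@@H](O)[C@H](O)C=C(C(=O)OC)[C@@H]1O | intermediate
8 | methyl (3aR,4S,7R,7aS)-4,7-dihydroxy-2,2-dimethyl-3a,4,7,7a-tetrahydro-1,3-benzodioxole-5-carboxylate | CC1(C)O[C@H]2[C@@H](O1)[C@H](O)C=C(C(=O)OC)[C@@H]2O | intermediate
9 | methyl (3aR,4S,7R,7aR)-7-[(tert-butyldimethylsilyl)oxy]-4-hydroxy-2,2-dimethyl-3a,4,7,7a-tetrahydro-1,3-benzodioxole-5-carboxylate | CC1(C)O[C@H]2[C@@H](O1)[C@H](O[Si](C)(C)C(C)(C)C)C=C(C(=O)OC)[C@@H]2O | intermediate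
10 | (3aR,4S,7R,7aR)-7-[(tert-butyldimethylsilyl)oxy]-5-(hydroxymethyl)-2,2-dimethyl-3a,4,7,7a-tetrahydro-1,3-benzodioxol-4-ol | CC1(C)O[C@H]2[C@@H](O1)[C@H](O[Si](C)(C)C(C)(C)C)C=C(CO)[C@@H]2O | intermediate
11 | benzoyl chloride | O=C(Cl)c1ccccc1 | starting material
12 | [(3aR,4S,7R,7aR)-4-(benzoyloxy)-7-[(tert-butyldimethylsilyl)oxy]-2,2-dimethyl-3a,4,7,7a-tetrahydro-1,3-benzodioxol-5-yl]methyl benzoate | CC1(C)O[C@H]2[C@@H](O1)[C@H](O[Si](C)(C)C(C)(C)C)C=C(COC(=O)c3ccccc3)[C@@H]2OC(=O)c3ccccc3 | intermediate
13 | [(3R,4S,5S,6S)-6-(benzoyloxy)-3,4,5-trihydroxycyclohex-1-en-1-yl]methyl benzoate | O[C@H]1[C@@H](O)[C@H](O)C=C(COC(=O)c2ccccc2)[C@@H]1OC(=O)c1ccccc1 | intermediate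
14 | [(3aR,4S,7R,7aS)-4-(benzoyloxy)-7-hydroxy-2-methoxy-2-methyl-3a,4,7,7a-tetrahydro-1,3-benzodioxol-5-yl]methyl benzoate (C1/C2 cyclic orthoacetate, both epimers at the orthoester carbon) | COC1(C)O[C@H]2[C@@H](O1)[C@H](O)C=C(COC(=O)c3ccccc3)[C@@H]2OC(=O)c3ccccc3 | intermediate (not isolated)
15 | [(3R,4S,5S,6S)-5-acetoxy-6-(benzoyloxy)-3,4-dihydroxycyclohex-1-en-1-yl]methyl benzoate (CNP0213675.1) | CC(=O)O[C@H]1[C@@H](O)[C@H](O)C=C(COC(=O)c2ccccc2)[C@@H]1OC(=O)c1ccccc1 | target

**Step count and risks**
Total steps: 9. Longest linear sequence: 9 steps (1 to 15).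

Step 5, incomplete discrimination between the two secondary allylic hydroxyls during silylation (silylation at C6-OH or at both hydroxyls alongside 9). The fallback removes the need for discrimination by tying C6-OH to C7-OH. It sets out from 8, which is reduced with iBu2AlH (CH2Cl2, −78 °C) to (3aR,4S,7R,7aS)-5-(hydroxymethyl)-2,2-dimethyl-3a,4,7,7a-tetrahydro-1,3-benzodioxole-4,7-diol F1. Condensation with PhB(OH)2 in toluene with azeotropic removal of water ties the C6/C7 1,3-diol into the six-membered cyclic phenylboronate F2, leaving C3-OH as the only free hydroxyl. Silylation with TBSOTf/2,6-lutidine gives the C3-O-TBS boronate F3, and boron is then exchanged onto pinacol (CH2Cl2, rt), which returns the route at 10.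

Step 9, non-selective collapse of the orthoester (acetate at C2), acetylation of C3-OH through an acyclic orthoester, or later C1-to-C2 acetyl migration. The fallback masks the trans C2/C3 diol instead of relying on orthoester regiochemistry. It sets out from 13, which is treated with 2,2,3,3-tetramethoxybutane, HC(OMe)3 and CSA (cat.) in MeOH at 60 °C. The butane-2,3-diacetal should form only on the trans-diequatorial C2/C3 pair (both methoxy groups axial), giving the C2,C3-O-(2,3-dimethoxybutane-2,3-diyl) acetal F4 with C1-OH free. Acetylation (Ac2O, pyridine, DMAP) gives the C1-acetate F5, and TFA/H2O (9:1, 0 °C) removes the diacetal to arrive at 15.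

Step 3, erosion of regioselectivity in the opening (water at C2, or capture of the protonated epoxide by 3-chlorobenzoic acid), loss of facial control through hydrogen bonding of the peracid to C6-OH, or acid-promoted dehydration during the one-flask hydrolysis. The fallback separates the two events and replaces water by a titanium-delivered carboxylate. It sets out from 5, which is epoxidised with mCPBA buffered by NaHCO3 (CH2Cl2, 0 °C), and epoxide 6 is isolated. Opening with PhCO2H and Ti(OiPr)4 (CH2Cl2, rt), where the titanium alkoxide of the C1 hydroxyl directs the carboxylate to C3 of the 2,3-epoxy alcohol with inversion, gives methyl (3R,4R,5R,6S)-3-(benzoyloxy)-4,5,6-trihydroxycyclohex-1-ene-1-carboxylate F6. Methanolysis (K2CO3 cat., MeOH, 0 °C) then returns the route at 7.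

**Further compounds**
F1 | step 5 | (3aR,4S,7R,7aS)-5-(hydroxymethyl)-2,2-dimethyl-3a,4,7,7a-tetrahydro-1,3-benzodioxole-4,7-diol | CC1(C)O[C@H]2[C@@H](O1)[C@H](O)C=C(CO)[C@@H]2O
F2 | step 5 | cyclic phenylboronate of F1 across O6 and O7 (2-phenyl-1,3,2-dioxaborinane; C3-OH free) | CC1(C)O[C@H]2[C@@H](O1)[C@H](O)C=C3COB(c4ccccc4)O[C@H]23
F3 | step 5 | C3-O-tert-butyldimethylsilyl ether of boronate F2 | CC1(C)O[C@H]2[C@@H](O1)[C@H](O[Si](C)(C)C(C)(C)C)C=C3COB(c4ccccc4)O[C@H]23
F4 | step 9 | C2,C3-O-(2,3-dimethoxybutane-2,3-diyl) acetal of triol 13 (methoxy groups axial; C1-OH free) | O[C@H]1[C@H]2O[C@](C)(OC)[C@@](C)(OC)O[C@@H]2C=C(COC(=O)c3ccccc3)[C@@H]1OC(=O)c3ccccc3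
F5 | step 9 | C1-O-acetate of diacetal F4 | CC(=O)O[C@H]1[C@H]2O[C@](C)(OC)[C@@](C)(OC)O[C@@H]2C=C(COC(=O)c3ccccc3)[C@@H]1OC(=O)c3ccccc3
F6 | step 3 | methyl (3R,4R,5R,6S)-3-(benzoyloxy)-4,5,6-trihydroxycyclohex-1-ene-1-carboxylate | O[C@H]1[C@@H](O)[C@H](OC(=O)c2ccccc2)C=C(C(=O)OC)[C@@H]1O
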